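**Strategy.** The pyranone (ring C) is cut at C4a–C4, C4–C3 and O1–C2. Ring A is a mirror-symmetric 2,4-diprenylphloroglucinol whose only unsubstituted carbon, the future C4a, lies between two equivalent oxygens (future O1 and the 5-hydroxyl oxygen). One palladium-catalysed operation therefore inserts carbon monoxide as C4 between C4a and the terminal carbon (C3) of a ring B arylacetylene and lets either ortho oxygen close 6-endo onto C2, giving the flavone. The precursor is the C4a iodide of the diprenylphloroglucinol, masked as its triacetate, together with CO and the MOM-protected ring B alkyne. The planar flavone defers the C2 stereocentre to a copper hydride conjugate reduction.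

Key step: step 7

Remark on ring B: the methyl ether sits on the oxygen para to the ring C attachment and the free hydroxyl meta to it (isovanillin pattern). A vanillin-type bromide would carry the methyl on the wrong oxygen, so the route starts from the bromocatechol aldehyde and methylates the para oxygen selectively.

Assumption: 3-bromo-4,5-dihydroxybenzaldehyde and tributyl(prenyl)stannane are taken as catalogue compounds (prenyl = 3-methylbut-2-en-1-yl throughout).

Assumption: (S)-DTBM-SEGPHOS is written as the ligand enantiomer that leads to (2S); the sense is to be confirmed in a pilot run and the (R)-ligand substituted if needed, nothing else changing.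

**Step 1**
Reactants: 1 phloroglucinol; 2 prenyl bromide
Product: 3 2,4-diprenylphloroglucinol
Conditions: 2 (2.0 equiv), 10% aq. KOH, 0 °C → rt, N2; chromatography
Reagents that add atoms: none
Why: C-alkylation of an ambident phenolate (SN2 on the allylic bromide), with water shielding the oxygens by hydrogen bonding; the mono-, di- and tri-prenyl mixture expected is separated by chromatography, and the cheap triol makes the statistical loss acceptable.

**Step 2**
Reactants: 3 2,4-diprenylphloroglucinol
Product: 5 2-iodo-4,6-diprenylbenzene-1,3,5-triyl triacetate, via iodotriol 4 (not isolated)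
Conditions: NIS (1.0 equiv), MeCN, −40 → 0 °C; then Ac2O (4 equiv), Et3N (5 equiv), DMAP (cat.), 0 °C → rt, same flask
Reagents that add atoms: N-iodosuccinimide, O=C1CCC(=O)N1I; acetic anhydride, CC(=O)OC(C)=O
Why: Electrophilic aromatic iodination at the single free ring carbon, activated by three hydroxyls, should be far faster than iodonium formation at the prenyl olefins with one equivalent of NIS in the cold, and DMAP-catalysed O-acetylation in the same flask masks the oxidation-prone triol 4 before isolation.

**Step 3**
Reactants: 6 3-bromo-4,5-dihydroxybenzaldehyde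
Product: 7 3-bromo-5-hydroxy-4-methoxybenzaldehyde
Conditions: MeI (1.1 equiv), Li2CO3, DMF, 40 °C
Reagents that add atoms: iodomethane, CI
Why: The hydroxyl para to the formyl group and ortho to bromine is the more acidic one, so the weak base forms only that phenoxide and Williamson O-methylation should give the isovanillin pattern.

**Step 4**
Reactants: 7 3-bromo-5-hydroxy-4-methoxybenzaldehyde
Product: 8 3-bromo-4-methoxy-5-(methoxymethoxy)benzaldehyde
Conditions: MOMCl, i-Pr2NEt, CH2Cl2, 0 °C → rt
Reagents that add atoms: chloromethyl methyl ether, COCCl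
Why: O-alkylation of the remaining phenol by the α-chloro ether (acetal formation through the oxocarbenium ion) gives a MOM ether that survives the basic, organometallic and hydride steps and falls in the final acid step.

**Step 5**
Reactants: 8 3-bromo-4-methoxy-5-(methoxymethoxy)benzaldehyde; 9 tributyl(prenyl)stannane
Product: 10 4-methoxy-3-(methoxymethoxy)-5-prenylbenzaldehyde
Conditions: Pd(PPh3)4 (5 mol%), DMF, 95 °C
Reagents that add atoms: none
Why: Migita–Kosugi–Stille coupling, in which zerovalent palladium inserts into the aryl bromide, the allyl group is transferred from tin and reductive elimination at the less substituted terminus of the prenyl–palladium species should give the linear prenyl arene without touching the aldehyde.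

**Step 6**
Reactants: 10 4-methoxy-3-(methoxymethoxy)-5-prenylbenzaldehyde
Product: 11 5-ethynyl-2-methoxy-1-(methoxymethoxy)-3-prenylbenzene
Conditions: dimethyl (1-diazo-2-oxopropyl)phosphonate, K2CO3, MeOH, 0 °C → rt
Reagents that add atoms: dimethyl (1-diazo-2-oxopropyl)phosphonate, CC(=O)C(=[N+]=[N-])P(=O)(OC)OC
Why: Seyferth–Gilbert homologation in the Ohira–Bestmann variant, where methanolysis releases the diazomethylphosphonate anion, its Horner–Wadsworth–Emmons addition to the non-enolisable aldehyde, loss of N2 and 1,2-hydride shift of the alkylidene carbene give the terminal alkyne under conditions too mild for the MOM ether or the prenyl group.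

**Step 7**
Reactants: 5 2-iodo-4,6-diprenylbenzene-1,3,5-triyl triacetate; 11 5-ethynyl-2-methoxy-1-(methoxymethoxy)-3-prenylbenzene; 12 carbon monoxide
Product: 14 5,7-dihydroxy-4'-methoxy-3'-(methoxymethoxy)-6,8,5'-triprenylflavone, via alkynone 13 (not isolated)
Conditions: PdCl2(PPh3)2 (5 mol%), dppp (5 mol%), Et2NH (10 equiv), DBU (2 equiv), DMF, CO (3 bar), 50 °C, copper-free
Reagents that add atoms: none
Why: Zerovalent palladium inserts into the C–I bond of 5, CO inserts to give the aroyl–palladium species, and amine-assisted transfer of the acetylide of 11 followed by reductive elimination gives alkynone 13 (C4a–C4 and C4–C3). Diethylamine then cleaves the aryl acetates by aminolysis and, through reversible conjugate addition to the ynone, steers a liberated ortho phenoxide onto C2, which amounts to a 6-endo-dig oxa-Michael closure of ring C (O1–C2) and shuts out the 5-exo path to the aurone. The closest known reaction type is the palladium-catalysed carbonylative annulation of ortho-iodophenols and their acetates with terminal arylacetylenes to flavones. No stereocentre is formed. Carbonylation must outrun direct alkynylation and amide formation, which the two ortho oxygen substituents flanking the C–Pd bond secure by hindering direct coupling and attack at the acyl carbon while favouring CO insertion, helped by a few bar of CO and the absence of copper. The regiochemistry of closure needs no control because the mirror symmetry of 5 makes the two ortho oxygens equivalent, and the acetates keep the electron-rich iodide stable and release the phenols only in the flask.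

**Step 8**
Reactants: 14 5,7-dihydroxy-4'-methoxy-3'-(methoxymethoxy)-6,8,5'-triprenylflavone
Product: 15 4'-methoxy-5,7,3'-tris(methoxymethoxy)-6,8,5'-triprenylflavone
Conditions: NaH (3 equiv), MOMCl (3 equiv), DMF, 0 °C → rt
Reagents that add atoms: chloromethyl methyl ether, COCCl
Why: Williamson-type O-alkylation of both sodium phenoxides, the chelated 5-hydroxyl needing the strong base and polar solvent; every ring carbon is substituted, so C-alkylation is excluded, and full protection removes the acidic protons that would quench the copper hydride.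

**Step 9**
Reactants: 15 4'-methoxy-5,7,3'-tris(methoxymethoxy)-6,8,5'-triprenylflavone
Product: 17 (2S)-4'-methoxy-5,7,3'-tris(methoxymethoxy)-6,8,5'-triprenylflavanone, via silyl enol ether 16 (not isolated)
Conditions: Cu(OAc)2 (5 mol%), (S)-DTBM-SEGPHOS (5.5 mol%), (EtO)2MeSiH (3 equiv), toluene, 0 °C → rt; then aq. citric acid, THF, 0 °C
Reagents that add atoms: none
Why: Copper hydride-catalysed asymmetric conjugate reduction of a chromone, in which the bisphosphine-ligated CuH delivers hydride to C2 on the face of the planar C2=C3 bond selected by the C2-symmetric ligand and so sets (2S); the copper enolate is trapped by the silane as silyl enol ether 16, which cannot open by retro-oxa-Michael reaction, mild acid work-up gives the ketone, and the isolated trisubstituted prenyl olefins are not substrates for hydrocupration under these conditions.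

**Step 10**
Reactants: 17 (2S)-4'-methoxy-5,7,3'-tris(methoxymethoxy)-6,8,5'-triprenylflavanone
Product: 18 isoamoritin
Conditions: 3 M aq. HCl, MeOH, rt → 40 °C
Reagents that add atoms: none
Why: Acid-catalysed acetal cleavage (transacetalisation to methanol) removes the three MOM groups under conditions commonly used with ortho-prenylated phenols and mild enough to avoid chroman formation, and C2 should not epimerise because flavanone racemisation runs mainly through base-induced ring opening.

**Compound list**
1 | phloroglucinol (benzene-1,3,5-triol) | Oc1cc(O)cc(O)c1 | starting material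
2 | prenyl bromide (1-bromo-3-methylbut-2-ene) | CC(C)=CCBr | starting material
3 | 2,4-diprenylphloroglucinol (2,4-bis(3-methylbut-2-en-1-yl)benzene-1,3,5-triol) | Oc1cc(O)c(CC=C(C)C)c(O)c1CC=C(C)C | intermediate
4 | 2-iodo-4,6-diprenylbenzene-1,3,5-triol (formed in the flask, not isolated) | Oc1c(I)c(O)c(CC=C(C)C)c(O)c1CC=C(C)C | intermediate
5 | 2-iodo-4,6-diprenylbenzene-1,3,5-triyl triacetate | CC(=O)Oc1c(I)c(OC(C)=O)c(CC=C(C)C)c(OC(C)=O)c1CC=C(C)C | intermediate
6 | 3-bromo-4,5-dihydroxybenzaldehyde | O=Cc1cc(O)c(O)c(Br)c1 | starting material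
7 | 3-bromo-5-hydroxy-4-methoxybenzaldehyde | COc1c(O)cc(C=O)cc1Br | intermediate
8 | 3-bromo-4-methoxy-5-(methoxymethoxy)benzaldehyde | COCOc1cc(C=O)cc(Br)c1OC | intermediate
9 | tributyl(3-methylbut-2-en-1-yl)stannane | CCCC[Sn](CCCC)(CCCC)CC=C(C)C | starting material
10 | 4-methoxy-3-(methoxymethoxy)-5-(3-methylbut-2-en-1-yl)benzaldehyde | COCOc1cc(C=O)cc(CC=C(C)C)c1OC | intermediate
11 | 5-ethynyl-2-methoxy-1-(methoxymethoxy)-3-(3-methylbut-2-en-1-yl)benzene | C#Cc1cc(CC=C(C)C)c(OC)c(OCOC)c1 | intermediate
12 | carbon monoxide | [C-]#[O+] | starting material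
13 | 2-{3-[4-methoxy-3-(methoxymethoxy)-5-prenylphenyl]prop-2-ynoyl}-4,6-diprenylbenzene-1,3,5-triyl triacetate (formed in the flask, not isolated) | CC(=O)Oc1c(C(=O)C#Cc2cc(CC=C(C)C)c(OC)c(OCOC)c2)c(OC(C)=O)c(CC=C(C)C)c(OC(C)=O)c1CC=C(C)C | intermediate
14 | 5,7-dihydroxy-4'-methoxy-3'-(methoxymethoxy)-6,8,5'-triprenylflavone | COCOc1cc(C2=CC(=O)c3c(O)c(CC=C(C)C)c(O)c(CC=C(C)C)c3O2)cc(CC=C(C)C)c1OC | intermediate
15 | 4'-methoxy-5,7,3'-tris(methoxymethoxy)-6,8,5'-triprenylflavone | COCOc1cc(C2=CC(=O)c3c(OCOC)c(CC=C(C)C)c(OCOC)c(CC=C(C)C)c3O2)cc(CC=C(C)C)c1OC | intermediate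
16 | (2S)-4-[diethoxy(methyl)silyloxy]-4'-methoxy-5,7,3'-tris(methoxymethoxy)-6,8,5'-triprenyl-2H-flav-3-ene (formed in the flask, not isolated) | COCOc1cc([C@@H]2C=C(O[Si](C)(OCC)OCC)c3c(OCOC)c(CC=C(C)C)c(OCOC)c(CC=C(C)C)c3O2)cc(CC=C(C)C)c1OC | intermediate
17 | (2S)-4'-methoxy-5,7,3'-tris(methoxymethoxy)-6,8,5'-triprenylflavanone | COCOc1cc([C@@H]2CC(=O)c3c(OCOC)c(CC=C(C)C)c(OCOC)c(CC=C(C)C)c3O2)cc(CC=C(C)C)c1OC | intermediate
18 | isoamoritin, (2S)-5,7,3'-trihydroxy-4'-methoxy-6,8,5'-triprenylflavanone | COc1c(O)cc([C@@H]2CC(=O)c3c(O)c(CC=C(C)C)c(O)c(CC=C(C)C)c3O2)cc1CC=C(C)C | target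

**Count.** Total: 10 steps. Longest linear sequence: 8 steps (6 → 7 → 8 → 10 → 11 → 14 → 15 → 17 → 18).

**Steps most likely to fail**

1. Step 7. Direct alkynylation, amide formation by capture of the aroyl–palladium species with diethylamine, or proto-deiodination may outrun the carbonylative coupling, and part of the alkynone may close 5-exo. The fallback brings C4 in as a preformed formyl carbon instead of CO; it sets out from alkyne 11 and comes back at flavone 15, so that step 8 is skipped. Commercial 2,4,6-trihydroxybenzaldehyde (O=Cc1c(O)cc(O)cc1O) would be C-diprenylated with 2 (aq. KOH, 0 °C) to 2,4,6-trihydroxy-3,5-diprenylbenzaldehyde F1. MOMCl/i-Pr2NEt (2.2 equiv, CH2Cl2) should then give 2-hydroxy-4,6-bis(methoxymethoxy)-3,5-diprenylbenzaldehyde F2, the chelated hydroxyl staying free. After deprotonation of that phenol with i-PrMgCl, the lithium acetylide of 11 (n-BuLi, THF, −78 °C) would add to the aldehyde to give the racemic propargylic alcohol 1-[2-hydroxy-4,6-bis(methoxymethoxy)-3,5-diprenylphenyl]-3-[4-methoxy-3-(methoxymethoxy)-5-prenylphenyl]prop-2-yn-1-ol F3. MnO2 (CH2Cl2, rt) would oxidise it to the corresponding 2-hydroxyaryl alkynone F4, and Et2NH (EtOH, rt → 50 °C) would close F4 6-endo to 15.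

2. Step 9. The electron-rich 5,7-dioxygenated flavone may resist the bulky ligated copper hydride, or the facial selectivity may be poor. The fallback separates reduction from stereocontrol; it sets out from 15 and comes back at 17. A small achiral diphosphine–copper hydride (Cu(OAc)2, 1,2-bis(diphenylphosphino)benzene, PMHS, t-BuOH, toluene) would reduce 15 to the racemic protected flavanone F5. This would be resolved kinetically by asymmetric transfer hydrogenation (Cp*RhCl[(R,R)-TsDPEN], HCO2H/Et3N, EtOAc, rt). The (2R) enantiomer is expected to be reduced to the cis-(2R,4R)-flavan-4-ol F6, and the unreacted (2S)-flavanone 17 is separated by chromatography; the catalyst antipode is fixed after a pilot run.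

3. Step 2. Iodonium attack on a prenyl olefin followed by capture by a neighbouring hydroxyl (iodo-etherification), or over-iodination, may compete with ring iodination. The fallback delivers iodine to an aryllithium with no free hydroxyl present; it sets out from 3 and comes back at iodotriol 4, which is acetylated to 5 as in the second half of step 2. Compound 3 would be converted (NaH, MOMCl, DMF, 0 °C) to 1,3,5-tris(methoxymethoxy)-2,4-diprenylbenzene F7. n-BuLi (THF, 0 °C) should metalate the ring carbon between two MOM ethers (directed ortho-metalation), and 1,2-diiodoethane (−78 °C) would give 2-iodo-1,3,5-tris(methoxymethoxy)-4,6-diprenylbenzene F8. Brief HCl/MeOH (0 °C → rt) would then free 4.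

**Further compounds**
F1 | step 7 | 2,4,6-trihydroxy-3,5-bis(3-methylbut-2-en-1-yl)benzaldehyde | O=Cc1c(O)c(CC=C(C)C)c(O)c(CC=C(C)C)c1O
F2 | step 7 | 2-hydroxy-4,6-bis(methoxymethoxy)-3,5-bis(3-methylbut-2-en-1-yl)benzaldehyde | O=Cc1c(O)c(CC=C(C)C)c(OCOC)c(CC=C(C)C)c1OCOC
F3 | step 7 | 1-[2-hydroxy-4,6-bis(methoxymethoxy)-3,5-diprenylphenyl]-3-[4-methoxy-3-(methoxymethoxy)-5-prenylphenyl]prop-2-yn-1-ol (racemic) | OC(C#Cc1cc(CC=C(C)C)c(OC)c(OCOC)c1)c1c(O)c(CC=C(C)C)c(OCOC)c(CC=C(C)C)c1OCOC
F4 | step 7 | 1-[2-hydroxy-4,6-bis(methoxymethoxy)-3,5-diprenylphenyl]-3-[4-methoxy-3-(methoxymethoxy)-5-prenylphenyl]prop-2-yn-1-one | O=C(C#Cc1cc(CC=C(C)C)c(OC)c(OCOC)c1)c1c(O)c(CC=C(C)C)c(OCOC)c(CC=C(C)C)c1OCOC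
F5 | step 9 | racemic 4'-methoxy-5,7,3'-tris(methoxymethoxy)-6,8,5'-triprenylflavanone | COCOc1cc(C2CC(=O)c3c(OCOC)c(CC=C(C)C)c(OCOC)c(CC=C(C)C)c3O2)cc(CC=C(C)C)c1OC
F6 | step 9 | (2R,4R)-4'-methoxy-5,7,3'-tris(methoxymethoxy)-6,8,5'-triprenylflavan-4-ol | COCOc1cc([C@H]2C[C@@H](O)c3c(OCOC)c(CC=C(C)C)c(OCOC)c(CC=C(C)C)c3O2)cc(CC=C(C)C)c1OC
F7 | step 2 | 1,3,5-tris(methoxymethoxy)-2,4-bis(3-methylbut-2-en-1-yl)benzene | COCOc1cc(OCOC)c(CC=C(C)C)c(OCOC)c1CC=C(C)C
F8 | step 2 | 2-iodo-1,3,5-tris(methoxymethoxy)-4,6-bis(3-methylbut-2-en-1-yl)benzene | COCOc1c(I)c(OCOC)c(CC=C(C)C)c(OCOC)c1CC=C(C)C
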